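The numbers in the tables are calculated on assumed constants, and the scatter is random.

Count the charges first.

| setting | amber | grey | flask |
|---|---|---|---|
| substrate | 0.050 M | 0.050 M | 0.050 M |
| salt in the second phase | 0.045 M | 0.045 M | 0.0450 M |
| spent carrier | 5 mM | 11 mM | 7.5 mM |
| remark | run made earlier | run made earlier |  |
| time |  |  | 1.0 h |
| volume of the second phase over the first |  |  | 1.0 |

| run | time / min | target / % | substrate / % |
|---|---|---|---|
| amber | 10.0 | 30 | 68 |
| amber | 25.0 | 53 | 48 |
| amber | 50.0 | 68 | 33 |
| amber | 80.0 | 79 | 24 |
| grey | 10.0 | 48 | 52 |
| grey | 25.0 | 69 | 31 |
| grey | 50.0 | 79 | 24 |
| grey | 80.0 | 84 | 18 |

(each reading ± 2 percentage points)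

- charges count per volume of the first phase; a concentration in a rate is the amount of a species over the volume of its own phase; every rate counts per litre of the first phase
- the earlier runs hold the two phases in the same ratio of volumes as the flask asked about
- the reaction counts as stopped when no species that holds the substrate changes by six tenths of a point or more over the second half of the time

1. why nothing more happens at 1.0 h, or that something still does (all of the substrate has reacted / forward and back rates have come level / no working catalyst is left / the salt in the second phase has run out first / it is still moving)
2. the target standing at 1.0 h, as a percentage of the substrate charged
3. amount of target if the flask were left three thousand times as long, in percent of the substrate charged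

Add target and substrate along the rows and you get between 98.0% and 103% of the charge, so I read each substrate lost as one target. Now ask which charge bounds that target. The carrier does not: the last amber reading holds 7.90 targets per carrier charged, so it goes round. That leaves two amounts, salt and substrate, and I take one of each per target. Their ratio is 90.0%; call this salt charge over substrate charge, the share of the substrate that can end as target, the ceiling. The salt is the limiting reagent.

That solves the far end. For the near end, use the readings: with 2.20 times the carrier, grey at 25.0 min stands where amber stands at 50.0 min. Interpolating to 1.0 h gives amber 71.7% and grey 80.7%, then interpolating in carrier gives my estimate for this flask, about 75.4%, with the scatter of the readings on it. That is 15 percentage points under the ceiling. Amber and grey still rose 11 points and 5 points between their last readings, so I call this flask still moving.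

The forecast says it is still moving, 77%, 1.6 points above my figure, and 90%: “Left very long, it reaches the salt limit”.

The flask gives it is still moving, 77.2% and 90.0%.

    substrate + fresh carrier → target + spent carrier (k = 0.340 M⁻¹ s⁻¹)
    fresh carrier ⇌ dormant form (K = 0.210, k = 0.00270 s⁻¹)
    spent carrier + salt in the second phase ⇌ fresh carrier + spent salt in the second phase (K = 0.510, k = 0.640 M⁻¹ s⁻¹)

At 1.00 h this flask still holds 13% of its salt. After 10.0 h it stands at 89.9% target against the ceiling of 90.0%, with 0.0901% of the salt and 10.1% of the substrate left.

Take a neighbour flask with 0.12 M of substrate and the same salt: the ceiling drops to 37.5%. That neighbour gives 37.4% at 1.00 h, with 0.338% of its salt left and 62.6% of its substrate.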